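**Retrosynthetic overview**

1. The C40 chain is cut at C11=C12 and C11'=C12' into a ring A C15 ylide, the C10 trienedial and a ring B C15 ylide; two E-selective Wittig reactions of tributylphosphonium ylides join them, and the two silyl ethers fall last.
2. Ring A (C1–C6, the acetylenic end) is never closed: it is carried in intact, with C3, from (4R,6R)-actinol through its enol triflate and a Sonogashira coupling (C6–C7).
3. Ring B (C1'–C6', the 7',8'-dihydro end) is the only ring that is built, and so the last one closed: an intramolecular McMurry coupling unites the two carbonyl carbons C5' and C6' (like polarity) of an acyclic 1,6-diketone and leaves the double bond exactly at C5'=C6'.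
4. Enabling feature: the single, tetrasubstituted C5'=C6' bond of ring B is insulated from the polyene by the saturated C7'–C8' bridge, and O–C3' lies 1,3 to C5'. Ring B therefore maps onto a non-conjugated diketone (C5'=O and C6'=O, an extra oxidation level erased in the ring closure) that is an acetone aldol adduct.
5. The diketone comes from acetone, 2,2-dimethylpent-4-enal and a C4 silylalkyne Grignard reagent; a catalytic enantioselective aldol sets C3'.

Key step: step 10

Remark: carotenoid numbering is used (ring A = C1–C6, ring B = C1'–C6'); compounds 1, 5, 9, 10 and 25 are taken as purchasable; reagent-derived species made in a separate operation (enolate, Grignard reagent, ozonide, alanes, bromides, ylides) are numbered, surface-bound titanium species are not.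

**Route**

Step 1
Reactants: 1 (4R,6R)-4-hydroxy-2,2,6-trimethylcyclohexan-1-one (actinol)
Product: 2 (4R,6R)-4-(tert-butyldimethylsilyloxy)-2,2,6-trimethylcyclohexan-1-one
Conditions: TBSCl, imidazole, DMF, rt
Reagents that add atoms: tert-butyldimethylsilyl chloride, CC(C)(C)[Si](C)(C)Cl
Why: Imidazole-mediated silylation (silyl ether protection) of the unhindered secondary alcohol should proceed without touching either stereocentre.

Step 2
Reactants: 2 (4R,6R)-4-(tert-butyldimethylsilyloxy)-2,2,6-trimethylcyclohexan-1-one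
Product: 4 (4R)-4-(tert-butyldimethylsilyloxy)-2,6,6-trimethylcyclohex-1-en-1-yl trifluoromethanesulfonate, via lithium enolate 3 (not isolated)
Conditions: LiN(i-Pr)2, THF, −78 → 0 °C; then PhNTf2, −78 °C → rt
Reagents that add atoms: N-phenylbis(trifluoromethanesulfonimide), O=S(=O)(C(F)(F)F)N(c1ccccc1)S(=O)(=O)C(F)(F)F
Why: The ketone can enolise only toward the methyl-bearing carbon (the other α-carbon is quaternary), so enol triflate formation should give one regioisomer; the silyloxy carbon (later C3) is not involved.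

Step 3
Reactants: 4 the enol triflate; 5 (E)-3-methylpent-2-en-4-yn-1-ol
Product: 6 (2E)-5-[(4R)-4-(tert-butyldimethylsilyloxy)-2,6,6-trimethylcyclohex-1-en-1-yl]-3-methylpent-2-en-4-yn-1-ol
Conditions: Pd(PPh3)4 (5 mol %), CuI (10 mol %), i-Pr2NH, DMF, rt → 40 °C
Reagents that add atoms: none
Why: Sonogashira coupling of the vinyl triflate with the terminal alkyne should form C6–C7 and carry over the E geometry of the enyne already present in 5.

Step 4
Reactants: 6 the ring A C15 allylic alcohol
Product: 8 tributyl{(2E)-5-[(4R)-4-(tert-butyldimethylsilyloxy)-2,6,6-trimethylcyclohex-1-en-1-yl]-3-methylpent-2-en-4-yn-1-yl}phosphonium bromide, via allylic bromide 7 (not isolated)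
Conditions: CBr4, PPh3 (1.0 equiv), CH2Cl2, −20 °C; then PBu3, 0 °C → rt, dark
Reagents that add atoms: carbon tetrabromide, BrC(Br)(Br)Br; tributylphosphine, CCCCP(CCCC)CCCC
Why: Appel bromination (acid-free SN2 at the primary allylic carbon, so the silyl ether survives) followed by SN2 quaternisation of PBu3 should give the trialkylphosphonium salt, chosen because its ylide is E-selective and slow to scramble the 9E bond.

Step 5
Reactants: 9 4-bromo-1-(trimethylsilyl)but-1-yne; 10 2,2-dimethylpent-4-enal
Product: 12 rac-6,6-dimethyl-1-(trimethylsilyl)non-8-en-1-yn-5-ol, via Grignard reagent 11 (not isolated)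
Conditions: Mg, THF, rt (9 → 11); then 10, THF, 0 °C; aqueous work-up
Reagents that add atoms: none
Why: Grignard addition to a non-enolisable α-quaternary aldehyde should be clean; the racemic carbinol centre is removed in step 6.

Step 6
Reactants: 12 the secondary alcohol
Product: 13 6,6-dimethyl-1-(trimethylsilyl)non-8-en-1-yn-5-one
Conditions: Dess–Martin periodinane, CH2Cl2, rt
Reagents that add atoms: none
Why: Dess–Martin oxidation should convert the hindered secondary alcohol into the ketone (later C6'=O) under neutral conditions.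

Step 7
Reactants: 13 the enynone
Product: 15 3,3-dimethyl-4-oxo-8-(trimethylsilyl)oct-7-ynal, via secondary ozonide 14 (not isolated)
Conditions: O3, CH2Cl2, −78 °C (Sudan red end point); then Me2S, −78 °C → rt
Reagents that add atoms: ozone, [O-][O+]=O
Why: Ozonolysis with reductive work-up should cleave only the monosubstituted alkene, which reacts far faster with ozone than the silyl-capped alkyne, to give the C3' aldehyde.

Step 8
Reactants: 15 the keto aldehyde
Product: 16 (4S)-4-hydroxy-6,6-dimethyl-11-(trimethylsilyl)undec-10-yne-2,7-dione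
Conditions: (S)-N-[(1S,2S)-2-hydroxy-1,2-diphenylethyl]pyrrolidine-2-carboxamide (20 mol %), acetone (solvent), −25 °C
Reagents that add atoms: acetone, CC(C)=O
Why: Enamine-catalysed direct asymmetric aldol (List–Houk-type transition state): the acetone enamine of the L-prolinamide should attack the Re face of the hydrogen-bonded aldehyde and so set C3' (descriptor S here, R once in the ring), while the hindered α-quaternary ketone stays out.

Step 9
Reactants: 16 the aldol adduct
Product: 17 (4S)-4-(tert-butyldimethylsilyloxy)-6,6-dimethyl-11-(trimethylsilyl)undec-10-yne-2,7-dione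
Conditions: TBSCl, imidazole, DMF, 0 °C → rt
Reagents that add atoms: tert-butyldimethylsilyl chloride, CC(C)(C)[Si](C)(C)Cl
Why: Silylation of the secondary hydroxyl (silyl ether protection) should trap the open-chain form and block retro-aldol and hemiketal formation before the reductive coupling.

Step 10
Reactants: 17 the silylated 1,6-diketone
Product: 18 tert-butyldimethyl{[(1R)-3,5,5-trimethyl-4-[4-(trimethylsilyl)but-3-yn-1-yl]cyclohex-3-en-1-yl]oxy}silane
Conditions: TiCl3(DME)1.5, Zn–Cu couple, DME, reflux; 17 added by syringe pump over 30 h, then reflux 10 h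
Reagents that add atoms: none
Why: Low-valent titanium should transfer single electrons to both ketones; the two ketyl carbons C5' and C6', both electrophilic in 17, then couple to a titanium-bound pinacolate whose two C–O bonds are cleaved on the metal at reflux to give the C5'=C6' alkene. The closest known reaction type is the intramolecular McMurry coupling of 1,6-diketones to 1,2-dialkylcyclohexenes under high dilution. Ring B closes in a six-membered head-to-head carbonyl–carbonyl reductive closure in which the new bond becomes the endocyclic double bond, so the ring and its tetrasubstituted alkene arise together. No stereocentre is formed (both pinacol carbons end as sp2), and C3', set in step 8, is a non-enolisable carbinol carbon that cannot epimerise. The step needs cyclisation to win over intermolecular coupling, which the favoured ring size, the gem-dimethyl group at C1' and slow addition should secure, and it needs the double bond only at C5'=C6', which is guaranteed because the alkene can form solely between the two former carbonyl carbons, with none of the α- or γ-ring isomers of cationic cyclisations. The silyl ether, the silylalkyne and the saturated C7'–C8' link (no enone, hence no conjugate reduction) are features of 17 that the reagent should tolerate.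

Step 11
Reactants: 18 the ring B silylalkyne
Product: 19 tert-butyl{[(1R)-4-(but-3-yn-1-yl)-3,5,5-trimethylcyclohex-3-en-1-yl]oxy}dimethylsilane
Conditions: K2CO3 (cat.), MeOH, rt
Reagents that add atoms: none
Why: Base-catalysed methanolysis of the alkynyl C–Si bond (protiodesilylation) should be selective over the secondary silyl ether.

Step 12
Reactants: 19 the terminal alkyne
Product: 22 (2E)-5-[(4R)-4-(tert-butyldimethylsilyloxy)-2,6,6-trimethylcyclohex-1-en-1-yl]-3-methylpent-2-en-1-ol, via alkenylalane 20 (not isolated), via lithium alanate 21 (not isolated)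
Conditions: Me3Al, Cp2ZrCl2 (25 mol %), CH2Cl2, 0 °C → rt; volatiles removed; n-BuLi, THF/hexane, −78 °C; (CH2O)n, −78 °C → rt; aqueous work-up
Reagents that add atoms: trimethylaluminium, C[Al](C)C; formaldehyde (as paraformaldehyde), C=O
Why: Negishi zirconium-catalysed carboalumination should add methyl (to C9') and aluminium (to C10') syn across the terminal alkyne, fixing the 9'E trisubstituted alkene, and the derived alanate is hydroxymethylated by formaldehyde with retention.

Step 13
Reactants: 22 the ring B C15 allylic alcohol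
Product: 24 tributyl{(2E)-5-[(4R)-4-(tert-butyldimethylsilyloxy)-2,6,6-trimethylcyclohex-1-en-1-yl]-3-methylpent-2-en-1-yl}phosphonium bromide, via allylic bromide 23 (not isolated)
Conditions: CBr4, PPh3 (1.0 equiv), CH2Cl2, −20 °C; then PBu3, rt
Reagents that add atoms: carbon tetrabromide, BrC(Br)(Br)Br; tributylphosphine, CCCCP(CCCC)CCCC
Why: Appel bromination and SN2 quaternisation, as in step 4, should give the allylic trialkylphosphonium salt with the 9'E bond unchanged.

Step 14
Reactants: 24 the ring B phosphonium bromide; 25 (2E,4E,6E)-2,7-dimethylocta-2,4,6-trienedial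
Product: 27 (2E,4E,6E,8E,10E)-13-[(4R)-4-(tert-butyldimethylsilyloxy)-2,6,6-trimethylcyclohex-1-en-1-yl]-2,7,11-trimethyltrideca-2,4,6,8,10-pentaenal, via phosphonium ylide 26 (not isolated)
Conditions: NaN(SiMe3)2, THF, −78 °C (24 → 26); cannulated into 25 (2 equiv), THF, −78 °C → rt, dark
Reagents that add atoms: none
Why: Wittig olefination of one formyl group of the symmetric dialdehyde; allylic trialkylphosphonium ylides give mainly E-alkenes at the new C11'=C12' bond, and excess 25 plus the lower electrophilicity of the more conjugated product should favour mono-olefination.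

Step 15
Reactants: 27 the C25 aldehyde; 8 the ring A phosphonium bromide
Product: 29 (3R,3'R)-3,3'-bis(tert-butyldimethylsilyloxy)-7,8-didehydro-7',8'-dihydro-β,β-carotene (all-E), via phosphonium ylide 28 (not isolated)
Conditions: NaN(SiMe3)2, THF, −78 °C (8 → 28); then 27, −78 → 0 °C, dark, argon
Reagents that add atoms: none
Why: Wittig olefination forms C11=C12; the tributylphosphonium ylide should be E-selective, and its generation and capture at low temperature should leave the 9E enyne bond unscrambled, so no isomerisation step is needed afterwards.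

Step 16
Reactants: 29 the bis-silyl ether
Product: 30 (3R,3'R)-7,8-didehydro-7',8'-dihydro-β,β-carotene-3,3'-diol (all-E), the target
Conditions: Bu4NF, THF, 0 °C → rt, dark
Reagents that add atoms: none
Why: Fluoride-induced desilylation of both secondary silyl ethers under non-acidic conditions should free the diol without isomerising the polyene-yne.

**Compound list**

1 | (4R,6R)-4-hydroxy-2,2,6-trimethylcyclohexan-1-one (actinol) | O=C1C(C)(C)C[C@H](O)C[C@H]1C | starting material
2 | (4R,6R)-4-(tert-butyldimethylsilyloxy)-2,2,6-trimethylcyclohexan-1-one | O=C1C(C)(C)C[C@H](O[Si](C)(C)C(C)(C)C)C[C@H]1C | intermediate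
3 | lithium (4R)-4-(tert-butyldimethylsilyloxy)-2,6,6-trimethylcyclohex-1-en-1-olate | [Li+].[O-]C1=C(C)C[C@@H](O[Si](C)(C)C(C)(C)C)CC1(C)C | intermediate
4 | (4R)-4-(tert-butyldimethylsilyloxy)-2,6,6-trimethylcyclohex-1-en-1-yl trifluoromethanesulfonate | CC1=C(OS(=O)(=O)C(F)(F)F)C(C)(C)C[C@H](O[Si](C)(C)C(C)(C)C)C1 | intermediate
5 | (E)-3-methylpent-2-en-4-yn-1-ol | C#C/C(C)=C/CO | starting material
6 | (2E)-5-[(4R)-4-(tert-butyldimethylsilyloxy)-2,6,6-trimethylcyclohex-1-en-1-yl]-3-methylpent-2-en-4-yn-1-ol | CC1=C(C#C/C(C)=C/CO)C(C)(C)C[C@H](O[Si](C)(C)C(C)(C)C)C1 | intermediate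
7 | ring A allylic bromide (bromide of 6) | CC1=C(C#C/C(C)=C/CBr)C(C)(C)C[C@H](O[Si](C)(C)C(C)(C)C)C1 | intermediate
8 | ring A C15 tributylphosphonium bromide | CC1=C(C#C/C(C)=C/C[P+](CCCC)(CCCC)CCCC)C(C)(C)C[C@H](O[Si](C)(C)C(C)(C)C)C1.[Br-] | intermediate
9 | 4-bromo-1-(trimethylsilyl)but-1-yne | C[Si](C)(C)C#CCCBr | starting material
10 | 2,2-dimethylpent-4-enal | C=CCC(C)(C)C=O | starting material
11 | [4-(trimethylsilyl)but-3-yn-1-yl]magnesium bromide | C[Si](C)(C)C#CCC[Mg]Br | intermediate
12 | rac-6,6-dimethyl-1-(trimethylsilyl)non-8-en-1-yn-5-ol | C=CCC(C)(C)C(O)CCC#C[Si](C)(C)C | intermediate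
13 | 6,6-dimethyl-1-(trimethylsilyl)non-8-en-1-yn-5-one | C=CCC(C)(C)C(=O)CCC#C[Si](C)(C)C | intermediate
14 | secondary ozonide (1,2,4-trioxolane) of 13 | C1OC(CC(C)(C)C(=O)CCC#C[Si](C)(C)C)OO1 | intermediate
15 | 3,3-dimethyl-4-oxo-8-(trimethylsilyl)oct-7-ynal | O=CCC(C)(C)C(=O)CCC#C[Si](C)(C)C | intermediate
16 | (4S)-4-hydroxy-6,6-dimethyl-11-(trimethylsilyl)undec-10-yne-2,7-dione | CC(=O)C[C@@H](O)CC(C)(C)C(=O)CCC#C[Si](C)(C)C | intermediate
17 | (4S)-4-(tert-butyldimethylsilyloxy)-6,6-dimethyl-11-(trimethylsilyl)undec-10-yne-2,7-dione | CC(=O)C[C@@H](O[Si](C)(C)C(C)(C)C)CC(C)(C)C(=O)CCC#C[Si](C)(C)C | intermediate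
18 | tert-butyldimethyl{[(1R)-3,5,5-trimethyl-4-[4-(trimethylsilyl)but-3-yn-1-yl]cyclohex-3-en-1-yl]oxy}silane | CC1=C(CCC#C[Si](C)(C)C)C(C)(C)C[C@H](O[Si](C)(C)C(C)(C)C)C1 | intermediate
19 | tert-butyl{[(1R)-4-(but-3-yn-1-yl)-3,5,5-trimethylcyclohex-3-en-1-yl]oxy}dimethylsilane | CC1=C(CCC#C)C(C)(C)C[C@H](O[Si](C)(C)C(C)(C)C)C1 | intermediate
20 | (E)-alkenyldimethylalane from 19 | C[Al](C)/C=C(\C)CCC1=C(C)C[C@@H](O[Si](C)(C)C(C)(C)C)CC1(C)C | intermediate
21 | lithium butyl(dimethyl)alkenylalanate from 20 | [Li+].CCCC[Al-](C)(C)/C=C(\C)CCC1=C(C)C[C@@H](O[Si](C)(C)C(C)(C)C)CC1(C)C | intermediate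
22 | (2E)-5-[(4R)-4-(tert-butyldimethylsilyloxy)-2,6,6-trimethylcyclohex-1-en-1-yl]-3-methylpent-2-en-1-ol | OC/C=C(\C)CCC1=C(C)C[C@@H](O[Si](C)(C)C(C)(C)C)CC1(C)C | intermediate
23 | ring B allylic bromide (bromide of 22) | BrC/C=C(\C)CCC1=C(C)C[C@@H](O[Si](C)(C)C(C)(C)C)CC1(C)C | intermediate
24 | ring B C15 tributylphosphonium bromide | CCCC[P+](CCCC)(CCCC)C/C=C(\C)CCC1=C(C)C[C@@H](O[Si](C)(C)C(C)(C)C)CC1(C)C.[Br-] | intermediate
25 | (2E,4E,6E)-2,7-dimethylocta-2,4,6-trienedial | O=C/C(C)=C/C=C/C=C(C)/C=O | starting material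
26 | ring B phosphonium ylide from 24 | CCCC[P+](CCCC)(CCCC)[CH-]/C=C(\C)CCC1=C(C)C[C@@H](O[Si](C)(C)C(C)(C)C)CC1(C)C | intermediate
27 | (2E,4E,6E,8E,10E)-13-[(4R)-4-(tert-butyldimethylsilyloxy)-2,6,6-trimethylcyclohex-1-en-1-yl]-2,7,11-trimethyltrideca-2,4,6,8,10-pentaenal | O=C/C(C)=C/C=C/C=C(C)/C=C/C=C(\C)CCC1=C(C)C[C@@H](O[Si](C)(C)C(C)(C)C)CC1(C)C | intermediate
28 | ring A phosphonium ylide from 8 | CC1=C(C#C/C(C)=C/[CH-][P+](CCCC)(CCCC)CCCC)C(C)(C)C[C@H](O[Si](C)(C)C(C)(C)C)C1 | intermediate
29 | (3R,3'R)-3,3'-bis(tert-butyldimethylsilyloxy)-7,8-didehydro-7',8'-dihydro-β,β-carotene | CC1=C(C#C/C(C)=C/C=C/C(C)=C/C=C/C=C(C)/C=C/C=C(\C)CCC2=C(C)C[C@@H](O[Si](C)(C)C(C)(C)C)CC2(C)C)C(C)(C)C[C@H](O[Si](C)(C)C(C)(C)C)C1 | intermediate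
30 | (3R,3'R)-7,8-didehydro-7',8'-dihydro-β,β-carotene-3,3'-diol | CC1=C(C#C/C(C)=C/C=C/C(C)=C/C=C/C=C(C)/C=C/C=C(\C)CCC2=C(C)C[C@@H](O)CC2(C)C)C(C)(C)C[C@H](O)C1 | target

**Totals**

Total step count: 16. Longest linear sequence: 12 steps (steps 5–16); the ring A branch (steps 1–4) joins at step 15.

**Steps most likely to fail**

Step 10 (McMurry ring closure). The coupling may stop at the pinacol stage at the hindered α-quaternary ketone, compete with intermolecular coupling, or be undercut by β-elimination of the silyloxy group from the titanium-bound methyl ketone. The fallback sets out from 17 and still closes ring B, but by olefin metathesis. Both carbonyls are methylenated with Ph3P=CH2 (THF, 0 °C for the methyl ketone, then reflux for the hindered ketone) to give the 1,7-diene tert-butyl{[(4R)-2,6,6-trimethyl-7-methylidene-11-(trimethylsilyl)undec-1-en-10-yn-4-yl]oxy}dimethylsilane F1. Ring-closing metathesis with a second-generation Hoveyda–Grubbs-type catalyst carrying the less hindered N-o-tolyl carbene ligand (toluene, 80 °C, ethene purged) should then give the tetrasubstituted cyclohexene; this reaction type is known for cyclohexenes next to a gem-dimethyl carbon. The fallback comes back to the route at 18.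

Step 8 (asymmetric acetone aldol). Enantioface discrimination may be incomplete and self-condensation of the α-unbranched aldehyde may compete; an eroded configuration at C3' cannot be corrected later because ring A is already enantiopure. The fallback sets out from 15 and replaces the aldol by an allylation–oxidation sequence. Brown allylation with the B-allyldiisopinocampheylborane antipode that attacks the Re face (the reagent derived from (−)-α-pinene; Et2O, −78 °C; ethanolamine work-up) should give (4R)-4-hydroxy-6,6-dimethyl-11-(trimethylsilyl)undec-1-en-10-yn-7-one F2. Silylation (TBSCl, imidazole, DMF) gives its tert-butyldimethylsilyl ether F3, and Tsuji–Wacker oxidation of the terminal alkene (PdCl2, CuCl, O2, DMF/H2O) gives the methyl ketone. The fallback comes back to the route at 17.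

Step 15 (final Wittig). The 9E bond may scramble in the delocalised enyne–allyl ylide, and E-selectivity at the new C11=C12 bond may be incomplete. The fallback sets out from 6 and 27 and reverses the polarity of the union, so that no carbanion is ever generated next to the enyne. Alcohol 6 is oxidised with MnO2 (CH2Cl2, rt) to (2E)-5-[(4R)-4-(tert-butyldimethylsilyloxy)-2,6,6-trimethylcyclohex-1-en-1-yl]-3-methylpent-2-en-4-ynal F4. Aldehyde 27 is reduced with NaBH4 (MeOH/THF, 0 °C) to the C25 pentaenol F5, which is converted by CBr4/PPh3 into the C25 allylic bromide F6 and then by PBu3 into the C25 tributylphosphonium bromide F7. Deprotonation with NaN(SiMe3)2 (THF, −78 °C) gives the C25 ylide F8, which is condensed with F4; any hindered 11Z or 13Z isomer relaxes on gentle warming. The fallback comes back to the route at 29.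

**Further compounds**

F1 | step 10 | tert-butyl{[(4R)-2,6,6-trimethyl-7-methylidene-11-(trimethylsilyl)undec-1-en-10-yn-4-yl]oxy}dimethylsilane | C=C(C)C[C@@H](O[Si](C)(C)C(C)(C)C)CC(C)(C)C(=C)CCC#C[Si](C)(C)C
F2 | step 8 | (4R)-4-hydroxy-6,6-dimethyl-11-(trimethylsilyl)undec-1-en-10-yn-7-one | C=CC[C@@H](O)CC(C)(C)C(=O)CCC#C[Si](C)(C)C
F3 | step 8 | (4R)-4-(tert-butyldimethylsilyloxy)-6,6-dimethyl-11-(trimethylsilyl)undec-1-en-10-yn-7-one | C=CC[C@@H](O[Si](C)(C)C(C)(C)C)CC(C)(C)C(=O)CCC#C[Si](C)(C)C
F4 | step 15 | (2E)-5-[(4R)-4-(tert-butyldimethylsilyloxy)-2,6,6-trimethylcyclohex-1-en-1-yl]-3-methylpent-2-en-4-ynal | CC1=C(C#C/C(C)=C/C=O)C(C)(C)C[C@H](O[Si](C)(C)C(C)(C)C)C1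
F5 | step 15 | (2E,4E,6E,8E,10E)-13-[(4R)-4-(tert-butyldimethylsilyloxy)-2,6,6-trimethylcyclohex-1-en-1-yl]-2,7,11-trimethyltrideca-2,4,6,8,10-pentaen-1-ol | OC/C(C)=C/C=C/C=C(C)/C=C/C=C(\C)CCC1=C(C)C[C@@H](O[Si](C)(C)C(C)(C)C)CC1(C)C
F6 | step 15 | C25 allylic bromide (bromide of F5) | BrC/C(C)=C/C=C/C=C(C)/C=C/C=C(\C)CCC1=C(C)C[C@@H](O[Si](C)(C)C(C)(C)C)CC1(C)C
F7 | step 15 | C25 tributylphosphonium bromide | CCCC[P+](CCCC)(CCCC)C/C(C)=C/C=C/C=C(C)/C=C/C=C(\C)CCC1=C(C)C[C@@H](O[Si](C)(C)C(C)(C)C)CC1(C)C.[Br-]
F8 | step 15 | C25 phosphonium ylide from F7 | CCCC[P+](CCCC)(CCCC)[CH-]/C(C)=C/C=C/C=C(C)/C=C/C=C(\C)CCC1=C(C)C[C@@H](O[Si](C)(C)C(C)(C)C)CC1(C)C
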